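Ring B is disconnected at C2–C3 and at the C1–guaiacyl bond. The key step exploits the C1–C2–C3 triad of ring B: C1 carries the guaiacyl group, C2 a carboxyl-derived CH2OH and C3 the neighbouring CH2OH, which is the imprint of an aryl group added across a ring A-bound alkynoate followed by capture of a tethered alkene. One nickel-catalysed operation joins the arylboronic acid to C1, closes ring B (C2–C3) and sets C3 as a vinyl-bearing stereocentre. The precursor is a ring A arene carrying an ortho methyl propiolate unit and an (E)-but-2-enyl methyl carbonate. C3 then relays its configuration to C1 (hydrogenation) and C2 (equilibration).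

Key step: step 9

Remarks
- Numbering: tetralin numbering of the target is used throughout (C1 aryl methine, C2 and C3 the CH2OH-bearing carbons, C4 the CH2, C6 OMe, C7 and C8 OH). Ring A is the oxygenated benzo ring and ring B the carbocycle. The target is (1S,2R,3R): the C1 aryl group and the C3 CH2OH are cis, and the C2 CH2OH is trans to both.
- Assumption 1: bromination of 1 is taken to occur at C2 of the aldehyde (the future C8a), the only position both ortho to the free 3-OH and para to the 5-OMe; the regiochemistry would be confirmed on 2 before going on.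
- Assumption 2: the sense of induction of the nickel–phosphinooxazoline catalyst on this substrate cannot be predicted with confidence; the t-Bu-PHOX enantiomer that gives (3S)-15 would be chosen by trial.

Step 1
Reactants: 1 5-hydroxyvanillin (3,4-dihydroxy-5-methoxybenzaldehyde)
Product: 2 2-bromo-3,4-dihydroxy-5-methoxybenzaldehyde
Conditions: Br2 (1.05 equiv), NaOAc, AcOH, 15 °C
Reagents that add atoms: bromine, BrBr
Why: Electrophilic aromatic bromination is expected at the one position that is both ortho to the free 3-OH and para to the 5-OMe, which is why it is run before benzylation: the bis(benzyl) ether would offer two electronically matched positions and give regioisomers.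

Step 2
Reactants: 2 2-bromo-3,4-dihydroxy-5-methoxybenzaldehyde
Product: 3 3,4-bis(benzyloxy)-2-bromo-5-methoxybenzaldehyde
Conditions: BnBr (2.4 equiv), K2CO3, DMF, 60 °C
Reagents that add atoms: benzyl bromide, BrCc1ccccc1
Why: Williamson ether synthesis on both phenoxides should be clean in DMF, and benzyl is chosen because it survives every step up to the hydrogenation, where it falls off without a separate operation.

Step 3
Reactants: 3 3,4-bis(benzyloxy)-2-bromo-5-methoxybenzaldehyde; 4 ethynyltri(propan-2-yl)silane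
Product: 5 3,4-bis(benzyloxy)-5-methoxy-2-{[tri(propan-2-yl)silyl]ethynyl}benzaldehyde
Conditions: Pd(PPh3)2Cl2 (5 mol%), CuI (5 mol%), Et3N, THF, 65 °C
Reagents that add atoms: none
Why: Sonogashira coupling is placed here because the ortho formyl group activates the hindered C–Br bond towards oxidative addition to zerovalent palladium and because no aryl halide then remains to compete in step 6, while the bulky silyl cap keeps the alkyne inert until step 7.

Step 4
Reactants: 5 3,4-bis(benzyloxy)-5-methoxy-2-{[tri(propan-2-yl)silyl]ethynyl}benzaldehyde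
Product: 6 (3,4-bis(benzyloxy)-5-methoxy-2-{[tri(propan-2-yl)silyl]ethynyl}phenyl)methanol
Conditions: NaBH4, THF/MeOH, 0 °C
Reagents that add atoms: none
Why: Borohydride reduction of an aromatic aldehyde to the benzylic alcohol is chemoselective in the presence of the silylalkyne and the benzyl ethers.

Step 5
Reactants: 6 (3,4-bis(benzyloxy)-5-methoxy-2-{[tri(propan-2-yl)silyl]ethynyl}phenyl)methanol
Product: 7 {[2,3-bis(benzyloxy)-6-(bromomethyl)-4-methoxyphenyl]ethynyl}tri(propan-2-yl)silane
Conditions: PBr3 (0.4 equiv), CH2Cl2, 0 °C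
Reagents that add atoms: phosphorus tribromide, BrP(Br)Br
Why: Nucleophilic substitution of an electron-rich benzylic alcohol through its phosphite ester should be fast at 0 °C and leaves the silylalkyne and the ethers untouched; the bromide is used without storage.

Step 6
Reactants: 7 {[2,3-bis(benzyloxy)-6-(bromomethyl)-4-methoxyphenyl]ethynyl}tri(propan-2-yl)silane; 8 (E)-tert-butyldimethyl{[3-(4,4,5,5-tetramethyl-1,3,2-dioxaborolan-2-yl)prop-2-en-1-yl]oxy}silane
Product: 9 tert-butyl{[(E)-4-(3,4-bis(benzyloxy)-5-methoxy-2-{[tri(propan-2-yl)silyl]ethynyl}phenyl)but-2-en-1-yl]oxy}dimethylsilane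
Conditions: Pd(dppf)Cl2·CH2Cl2 (5 mol%), Cs2CO3, THF/H2O (10:1), 65 °C
Reagents that add atoms: none
Why: Suzuki–Miyaura coupling of a benzylic bromide with an (E)-alkenylboronate forms the C4–C3 bond with retention of alkene geometry, so the but-2-enyl chain is obtained as a single geometric isomer, whereas an alkene cross-metathesis would give E/Z mixtures and would engage the ortho alkyne in enyne metathesis.

Step 7
Reactants: 9 tert-butyl{[(E)-4-(3,4-bis(benzyloxy)-5-methoxy-2-{[tri(propan-2-yl)silyl]ethynyl}phenyl)but-2-en-1-yl]oxy}dimethylsilane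
Product: 10 (E)-4-[3,4-bis(benzyloxy)-2-ethynyl-5-methoxyphenyl]but-2-en-1-ol
Conditions: Bu4NF (2.5 equiv), THF, 0 °C to rt
Reagents that add atoms: none
Why: Fluoride-mediated desilylation cleaves the alkynyl C–Si bond and the silyl ether in one operation, exposing the terminal alkyne and the allylic alcohol, and nothing else in 9 is labile to fluoride.

Step 8
Reactants: 10 (E)-4-[3,4-bis(benzyloxy)-2-ethynyl-5-methoxyphenyl]but-2-en-1-ol; 11 methyl chloroformate (3 equiv)
Product: 13 methyl 3-{2,3-bis(benzyloxy)-4-methoxy-6-[(E)-4-(methoxycarbonyloxy)but-2-enyl]phenyl}propiolate, via dilithio derivative 12 (not isolated)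
Conditions: n-BuLi (2.05 equiv), THF, −78 °C; then inverse addition to ClCO2Me, −78 to 0 °C
Reagents that add atoms: none
Why: Deprotonation of the alcohol and the terminal alkyne followed by acylation of both lithium sites (alkoxide O-acylation and acetylide C-acylation) installs the allylic carbonate and the alkynoate together and last, because an allylic carbonate would be ionized by the zerovalent palladium of steps 3 and 6 and an alkynoate would not survive the nucleophiles and bases used earlier.

Step 9
Reactants: 13 methyl 3-{2,3-bis(benzyloxy)-4-methoxy-6-[(E)-4-(methoxycarbonyloxy)but-2-enyl]phenyl}propiolate; 14 (4-benzyloxy-3-methoxyphenyl)boronic acid (2 equiv)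
Product: 15 methyl (3S)-7,8-bis(benzyloxy)-1-[4-(benzyloxy)-3-methoxyphenyl]-6-methoxy-3-vinyl-3,4-dihydronaphthalene-2-carboxylate
Conditions: Ni(OAc)2·4H2O (10 mol%), t-Bu-PHOX [4-tert-butyl-2-(2-diphenylphosphinophenyl)-4,5-dihydrooxazole] (12 mol%, the enantiomer that delivers the (3S) product), CF3CH2OH, 80 °C
Reagents that add atoms: none
Why: Transmetalation of 14 to the ligand-bound divalent nickel acetate gives an arylnickel species that adds syn across the alkynoate with aryl to C1 and nickel to C2; the alkenylnickel then interconverts its E and Z forms through an O-bound nickel allenoate, and only the isomer with nickel cis to ring A can insert the tethered alkene and expel the carbonate by β-oxygen elimination, which leaves the C3 vinyl group and returns divalent nickel. The closest known reaction type is the nickel-catalysed anti-arylmetallative cyclization of alkyne-tethered allylic phosphates and related electrophiles with arylboronic acids, of which this aryl-tethered alkynoate closing a six-membered ring is a new member. Ring B closes by 6-exo-trig migratory insertion (C2–C3 bond), with the C1=C2 alkene ending endocyclic. The C3 stereocentre is set in that insertion by the chiral P,N ligand, which differentiates the two faces of the geometrically pure (E)-alkene. The step needs arylnickelation with aryl on the carbon remote from the ester, which the polarization of the alkynoate and the stabilization of nickel next to the ester secure, and cyclization faster than protonation of the alkenylnickel, which the easy allenoate isomerization and the short ortho tether favour.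

Step 10
Reactants: 15 methyl (3S)-7,8-bis(benzyloxy)-1-[4-(benzyloxy)-3-methoxyphenyl]-6-methoxy-3-vinyl-3,4-dihydronaphthalene-2-carboxylate
Product: 17 (3R)-7,8-bis(benzyloxy)-1-[4-(benzyloxy)-3-methoxyphenyl]-6-methoxy-2-(methoxycarbonyl)-3,4-dihydronaphthalene-3-carboxylic acid, via aldehyde 16 (not isolated)
Conditions: OsO4 (2 mol%), NaIO4 (4 equiv), 2,6-lutidine, dioxane/H2O (3:1), rt; then crude: NaClO2, NaH2PO4, 2-methyl-2-butene, t-BuOH/H2O, 0 °C
Reagents that add atoms: osmium tetroxide, O=[Os](=O)(=O)=O (oxygen carrier, reoxidized by sodium periodate, [Na+].[O-][I](=O)(=O)=O); sodium chlorite, [Na+].[O-]Cl=O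
Why: Lemieux–Johnson cleavage attacks only the monosubstituted vinyl group (the tetrasubstituted, ester-conjugated C1=C2 alkene is inert to OsO4 here), and Pinnick oxidation of the crude aldehyde under buffered conditions converts it at once into the acid, so that C3, which in the aldehyde is both α to the carbonyl group and allylic, is not left exposed to enolization.

Step 11
Reactants: 17 (3R)-7,8-bis(benzyloxy)-1-[4-(benzyloxy)-3-methoxyphenyl]-6-methoxy-2-(methoxycarbonyl)-3,4-dihydronaphthalene-3-carboxylic acid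
Product: 18 (1S,2S,3R)-7,8-dihydroxy-1-(4-hydroxy-3-methoxyphenyl)-6-methoxy-2-(methoxycarbonyl)-1,2,3,4-tetrahydronaphthalene-3-carboxylic acid (all-cis)
Conditions: H2 (10 bar), Pd(OH)2/C, EtOAc/MeOH, 40 °C
Reagents that add atoms: none
Why: Heterogeneous catalytic hydrogenation should deliver both hydrogen atoms to the face of the C1=C2 alkene opposite the C3 carboxyl group, which allylic strain with the C2 ester holds pseudo-axial, so that C1 becomes (S) with the aryl group cis to the C3 substituent and C2 is formed cis to both (corrected in step 12), while hydrogenolysis removes the three benzyl ethers.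

Step 12
Reactants: 18 (1S,2S,3R)-7,8-dihydroxy-1-(4-hydroxy-3-methoxyphenyl)-6-methoxy-2-(methoxycarbonyl)-1,2,3,4-tetrahydronaphthalene-3-carboxylic acid
Product: 20 dimethyl (1S,2R,3R)-7,8-dihydroxy-1-(4-hydroxy-3-methoxyphenyl)-6-methoxy-1,2,3,4-tetrahydronaphthalene-2,3-dicarboxylate, via trans half-ester 19 (not isolated)
Conditions: NaOMe (8 equiv), degassed MeOH, reflux, argon; then HCl in MeOH (excess), reflux
Reagents that add atoms: methanol, CO
Why: Base-mediated epimerization through the ester enolate moves only C2, because C3 is held as a carboxylate that does not enolize under methoxide and C1 has no acidifying group, so the all-cis compound should relax to the 1,2-trans-2,3-trans isomer with the C2 ester trans to both neighbours; Fischer esterification in the same flask then gives the diester without touching a stereocentre, and the diester itself is deliberately not equilibrated because the C8 oxygen peri to the C1 aryl group could make the 1,2-cis-2,3-trans isomer the sink once C3 can move.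

Step 13
Reactants: 20 dimethyl (1S,2R,3R)-7,8-dihydroxy-1-(4-hydroxy-3-methoxyphenyl)-6-methoxy-1,2,3,4-tetrahydronaphthalene-2,3-dicarboxylate
Product: 21 (1S,2R,3R)-1-(4-hydroxy-3-methoxyphenyl)-2,3-bis(hydroxymethyl)-6-methoxy-1,2,3,4-tetrahydronaphthalene-7,8-diol (target, CNP0219328.1)
Conditions: LiAlH4 (8 equiv), THF, 0 °C to reflux; aqueous potassium sodium tartrate, then dilute HCl
Reagents that add atoms: none
Why: Lithium aluminium hydride reduction of both methyl esters to primary alcohols, with the phenols carried as aluminium phenoxides and released on work-up, completes the target, and no stereocentre can epimerize under hydride, so (1S,2R,3R) is retained.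

Compound list
1 | 5-hydroxyvanillin (3,4-dihydroxy-5-methoxybenzaldehyde) | COc1cc(C=O)cc(O)c1O | starting material
2 | 2-bromo-3,4-dihydroxy-5-methoxybenzaldehyde | COc1cc(C=O)c(Br)c(O)c1O | intermediate
3 | 3,4-bis(benzyloxy)-2-bromo-5-methoxybenzaldehyde | COc1cc(C=O)c(Br)c(OCc2ccccc2)c1OCc1ccccc1 | intermediate
4 | ethynyltri(propan-2-yl)silane | C#C[Si](C(C)C)(C(C)C)C(C)C | starting material
5 | 3,4-bis(benzyloxy)-5-methoxy-2-{[tri(propan-2-yl)silyl]ethynyl}benzaldehyde | COc1cc(C=O)c(C#C[Si](C(C)C)(C(C)C)C(C)C)c(OCc2ccccc2)c1OCc1ccccc1 | intermediate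
6 | (3,4-bis(benzyloxy)-5-methoxy-2-{[tri(propan-2-yl)silyl]ethynyl}phenyl)methanol | COc1cc(CO)c(C#C[Si](C(C)C)(C(C)C)C(C)C)c(OCc2ccccc2)c1OCc1ccccc1 | intermediate
7 | {[2,3-bis(benzyloxy)-6-(bromomethyl)-4-methoxyphenyl]ethynyl}tri(propan-2-yl)silane | COc1cc(CBr)c(C#C[Si](C(C)C)(C(C)C)C(C)C)c(OCc2ccccc2)c1OCc1ccccc1 | intermediate
8 | (E)-tert-butyldimethyl{[3-(4,4,5,5-tetramethyl-1,3,2-dioxaborolan-2-yl)prop-2-en-1-yl]oxy}silane | CC(C)(C)[Si](C)(C)OC/C=C/B1OC(C)(C)C(C)(C)O1 | starting material
9 | tert-butyl{[(E)-4-(3,4-bis(benzyloxy)-5-methoxy-2-{[tri(propan-2-yl)silyl]ethynyl}phenyl)but-2-en-1-yl]oxy}dimethylsilane | COc1cc(C/C=C/CO[Si](C)(C)C(C)(C)C)c(C#C[Si](C(C)C)(C(C)C)C(C)C)c(OCc2ccccc2)c1OCc1ccccc1 | intermediate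
10 | (E)-4-[3,4-bis(benzyloxy)-2-ethynyl-5-methoxyphenyl]but-2-en-1-ol | COc1cc(C/C=C/CO)c(C#C)c(OCc2ccccc2)c1OCc1ccccc1 | intermediate
11 | methyl chloroformate | COC(=O)Cl | starting material
12 | dilithio derivative of 10 (lithium alkynide and lithium alkoxide) | COc1cc(C/C=C/CO[Li])c(C#C[Li])c(OCc2ccccc2)c1OCc1ccccc1 | intermediate (not isolated)
13 | methyl 3-{2,3-bis(benzyloxy)-4-methoxy-6-[(E)-4-(methoxycarbonyloxy)but-2-enyl]phenyl}propiolate | COC(=O)C#Cc1c(C/C=C/COC(=O)OC)cc(OC)c(OCc2ccccc2)c1OCc1ccccc1 | intermediate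
14 | (4-benzyloxy-3-methoxyphenyl)boronic acid | COc1cc(B(O)O)ccc1OCc1ccccc1 | starting material
15 | methyl (3S)-7,8-bis(benzyloxy)-1-[4-(benzyloxy)-3-methoxyphenyl]-6-methoxy-3-vinyl-3,4-dihydronaphthalene-2-carboxylate | COC(=O)C1=C(c2ccc(OCc3ccccc3)c(OC)c2)c2c(cc(OC)c(OCc3ccccc3)c2OCc2ccccc2)C[C@H]1C=C | intermediate
16 | methyl (3R)-7,8-bis(benzyloxy)-1-[4-(benzyloxy)-3-methoxyphenyl]-3-formyl-6-methoxy-3,4-dihydronaphthalene-2-carboxylate | COC(=O)C1=C(c2ccc(OCc3ccccc3)c(OC)c2)c2c(cc(OC)c(OCc3ccccc3)c2OCc2ccccc2)C[C@H]1C=O | intermediate (not isolated)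
17 | (3R)-7,8-bis(benzyloxy)-1-[4-(benzyloxy)-3-methoxyphenyl]-6-methoxy-2-(methoxycarbonyl)-3,4-dihydronaphthalene-3-carboxylic acid | COC(=O)C1=C(c2ccc(OCc3ccccc3)c(OC)c2)c2c(cc(OC)c(OCc3ccccc3)c2OCc2ccccc2)C[C@H]1C(=O)O | intermediate
18 | (1S,2S,3R)-7,8-dihydroxy-1-(4-hydroxy-3-methoxyphenyl)-6-methoxy-2-(methoxycarbonyl)-1,2,3,4-tetrahydronaphthalene-3-carboxylic acid (all-cis) | COc1cc([C@H]2c3c(cc(OC)c(O)c3O)C[C@@H](C(=O)O)[C@H]2C(=O)OC)ccc1O | intermediate
19 | (1S,2R,3R)-7,8-dihydroxy-1-(4-hydroxy-3-methoxyphenyl)-6-methoxy-2-(methoxycarbonyl)-1,2,3,4-tetrahydronaphthalene-3-carboxylic acid (all-trans) | COc1cc([C@H]2c3c(cc(OC)c(O)c3O)C[C@@H](C(=O)O)[C@@H]2C(=O)OC)ccc1O | intermediate (not isolated)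
20 | dimethyl (1S,2R,3R)-7,8-dihydroxy-1-(4-hydroxy-3-methoxyphenyl)-6-methoxy-1,2,3,4-tetrahydronaphthalene-2,3-dicarboxylate | COc1cc([C@H]2c3c(cc(OC)c(O)c3O)C[C@@H](C(=O)OC)[C@@H]2C(=O)OC)ccc1O | intermediate
21 | (1S,2R,3R)-1-(4-hydroxy-3-methoxyphenyl)-2,3-bis(hydroxymethyl)-6-methoxy-1,2,3,4-tetrahydronaphthalene-7,8-diol | COc1cc([C@H]2c3c(cc(OC)c(O)c3O)C[C@@H](CO)[C@@H]2CO)ccc1O | target

Total step count: 13. Longest linear sequence: 13 steps (1 to 21).

Steps most likely to fail

Step 9. The alkenylnickel may be protonated by the solvent before the six-ring insertion (simple hydroarylation), the carbonate may be ionized by adventitious low-valent nickel, or the ligand may discriminate the alkene faces poorly. Enantiomeric purity would be checked at 15 and could be raised by crystallizing acid 17 as a salt with an enantiopure amine. The fallback sets out from 13 and comes back at 15, forming the same C2–C3 bond by allylic alkylation and the C1–aryl bond by cross-coupling. Conjugate addition of morpholine to the alkynoate (MeOH, rt) gives the enamino ester methyl (E)-3-{2,3-bis(benzyloxy)-4-methoxy-6-[(E)-4-(methoxycarbonyloxy)but-2-enyl]phenyl}-3-(morpholin-4-yl)prop-2-enoate F1. Hydrolysis (1 M HCl, THF) gives the β-keto ester methyl 3-{2,3-bis(benzyloxy)-4-methoxy-6-[(E)-4-(methoxycarbonyloxy)but-2-enyl]phenyl}-3-oxopropanoate F2. Intramolecular Tsuji–Trost allylic alkylation (Pd2(dba)3, trans-DACH-phenyl bisphosphine ligand of the appropriate hand, CH2Cl2, rt) closes ring B in the same 6-exo sense and sets C3, giving methyl (3S)-7,8-bis(benzyloxy)-6-methoxy-1-oxo-3-vinyl-1,2,3,4-tetrahydronaphthalene-2-carboxylate F3. NaH and PhNTf2 (THF) convert it into the enol triflate methyl (3S)-7,8-bis(benzyloxy)-6-methoxy-1-(trifluoromethanesulfonyloxy)-3-vinyl-3,4-dihydronaphthalene-2-carboxylate F4. Suzuki–Miyaura coupling with 14 (Pd(PPh3)4, K3PO4, dioxane/H2O, 80 °C) introduces the C1 aryl group and returns 15.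

Step 11. Reduction of the hindered tetrasubstituted alkene may stall after debenzylation. Palladium may also shift the double bond into the C2–C3 position before reducing it, which would erase C3. Carboxyl-directed adsorption may erode the facial selectivity, which after step 12 would show up as material of the (1R) series. The fallback sets out from 17 and comes back at 18, replacing surface hydrogenation by electron-transfer conjugate reduction. Mg in MeOH (rt) reduces the β,β-diaryl acrylate, with protonation of C1 expected anti to the C3 carboxylate, to give (1S,2S,3R)-7,8-bis(benzyloxy)-1-[4-(benzyloxy)-3-methoxyphenyl]-6-methoxy-2-(methoxycarbonyl)-1,2,3,4-tetrahydronaphthalene-3-carboxylic acid F5. Partial C2 epimerization under the basic conditions is of no consequence, since step 12 equilibrates C2. Hydrogenolysis of the benzyl ethers alone (H2 1 atm, Pd/C, EtOAc/MeOH) then returns 18.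

Step 12. Enolization of the polyanionic half-ester may be slow. The methyl ester may migrate between the C2 and C3 carboxyl groups through a cyclic anhydride, which would unlock C3 and open the drift to the 1,2-cis-2,3-trans series. The catecholate may also oxidize in air. The fallback sets out from 17 and comes back at 21, locking C3 as an ether instead of a carboxylate. Chemoselective reduction of the acid (BH3·THF, 0 °C) gives methyl (3R)-7,8-bis(benzyloxy)-1-[4-(benzyloxy)-3-methoxyphenyl]-3-(hydroxymethyl)-6-methoxy-3,4-dihydronaphthalene-2-carboxylate F6. Immediate silylation (TBSCl, imidazole, DMF) gives the silyl ether methyl (3R)-7,8-bis(benzyloxy)-1-[4-(benzyloxy)-3-methoxyphenyl]-3-{[(tert-butyldimethylsilyl)oxy]methyl}-6-methoxy-3,4-dihydronaphthalene-2-carboxylate F7. Hydrogenation (H2, Pd(OH)2/C, EtOAc) gives all-cis methyl (1S,2S,3R)-3-{[(tert-butyldimethylsilyl)oxy]methyl}-7,8-dihydroxy-1-(4-hydroxy-3-methoxyphenyl)-6-methoxy-1,2,3,4-tetrahydronaphthalene-2-carboxylate F8. NaOMe in MeOH (reflux, argon) epimerizes C2, the only enolizable centre, to the all-trans ester methyl (1S,2R,3R)-3-{[(tert-butyldimethylsilyl)oxy]methyl}-7,8-dihydroxy-1-(4-hydroxy-3-methoxyphenyl)-6-methoxy-1,2,3,4-tetrahydronaphthalene-2-carboxylate F9. LiAlH4 (THF) reduces the ester to (1S,2R,3R)-3-{[(tert-butyldimethylsilyl)oxy]methyl}-2-(hydroxymethyl)-1-(4-hydroxy-3-methoxyphenyl)-6-methoxy-1,2,3,4-tetrahydronaphthalene-7,8-diol F10, and HCl in MeOH removes the silyl group to give 21.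

Further compounds
F1 | step 9 | methyl (E)-3-{2,3-bis(benzyloxy)-4-methoxy-6-[(E)-4-(methoxycarbonyloxy)but-2-enyl]phenyl}-3-(morpholin-4-yl)prop-2-enoate | COC(=O)/C=C(/N1CCOCC1)c1c(C/C=C/COC(=O)OC)cc(OC)c(OCc2ccccc2)c1OCc1ccccc1
F2 | step 9 | methyl 3-{2,3-bis(benzyloxy)-4-methoxy-6-[(E)-4-(methoxycarbonyloxy)but-2-enyl]phenyl}-3-oxopropanoate | COC(=O)CC(=O)c1c(C/C=C/COC(=O)OC)cc(OC)c(OCc2ccccc2)c1OCc1ccccc1
F3 | step 9 | methyl (3S)-7,8-bis(benzyloxy)-6-methoxy-1-oxo-3-vinyl-1,2,3,4-tetrahydronaphthalene-2-carboxylate (C2 epimers and enol) | COC(=O)C1C(=O)c2c(cc(OC)c(OCc3ccccc3)c2OCc2ccccc2)C[C@H]1C=C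
F4 | step 9 | methyl (3S)-7,8-bis(benzyloxy)-6-methoxy-1-(trifluoromethanesulfonyloxy)-3-vinyl-3,4-dihydronaphthalene-2-carboxylate | COC(=O)C1=C(OS(=O)(=O)C(F)(F)F)c2c(cc(OC)c(OCc3ccccc3)c2OCc2ccccc2)C[C@H]1C=C
F5 | step 11 | (1S,2S,3R)-7,8-bis(benzyloxy)-1-[4-(benzyloxy)-3-methoxyphenyl]-6-methoxy-2-(methoxycarbonyl)-1,2,3,4-tetrahydronaphthalene-3-carboxylic acid | COc1cc([C@H]2c3c(cc(OC)c(OCc4ccccc4)c3OCc3ccccc3)C[C@@H](C(=O)O)[C@H]2C(=O)OC)ccc1OCc1ccccc1
F6 | step 12 | methyl (3R)-7,8-bis(benzyloxy)-1-[4-(benzyloxy)-3-methoxyphenyl]-3-(hydroxymethyl)-6-methoxy-3,4-dihydronaphthalene-2-carboxylate | COC(=O)C1=C(c2ccc(OCc3ccccc3)c(OC)c2)c2c(cc(OC)c(OCc3ccccc3)c2OCc2ccccc2)C[C@H]1CO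
F7 | step 12 | methyl (3R)-7,8-bis(benzyloxy)-1-[4-(benzyloxy)-3-methoxyphenyl]-3-{[(tert-butyldimethylsilyl)oxy]methyl}-6-methoxy-3,4-dihydronaphthalene-2-carboxylate | COC(=O)C1=C(c2ccc(OCc3ccccc3)c(OC)c2)c2c(cc(OC)c(OCc3ccccc3)c2OCc2ccccc2)C[C@H]1CO[Si](C)(C)C(C)(C)C
F8 | step 12 | methyl (1S,2S,3R)-3-{[(tert-butyldimethylsilyl)oxy]methyl}-7,8-dihydroxy-1-(4-hydroxy-3-methoxyphenyl)-6-methoxy-1,2,3,4-tetrahydronaphthalene-2-carboxylate | COc1cc([C@H]2c3c(cc(OC)c(O)c3O)C[C@@H](CO[Si](C)(C)C(C)(C)C)[C@H]2C(=O)OC)ccc1O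
F9 | step 12 | methyl (1S,2R,3R)-3-{[(tert-butyldimethylsilyl)oxy]methyl}-7,8-dihydroxy-1-(4-hydroxy-3-methoxyphenyl)-6-methoxy-1,2,3,4-tetrahydronaphthalene-2-carboxylate | COc1cc([C@H]2c3c(cc(OC)c(O)c3O)C[C@@H](CO[Si](C)(C)C(C)(C)C)[C@@H]2C(=O)OC)ccc1O
F10 | step 12 | (1S,2R,3R)-3-{[(tert-butyldimethylsilyl)oxy]methyl}-2-(hydroxymethyl)-1-(4-hydroxy-3-methoxyphenyl)-6-methoxy-1,2,3,4-tetrahydronaphthalene-7,8-diol | COc1cc([C@H]2c3c(cc(OC)c(O)c3O)C[C@@H](CO[Si](C)(C)C(C)(C)C)[C@@H]2CO)ccc1O
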